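**Strategy.** Ring A (C1–C5, C10; abietane numbering) is disconnected across C3–C4 and C5–C10. The C4=C5 unit, activated by the C4 ester, is a tiglate-type dienophile and C10(CH3)=C1–C2=C3 is a diene. Because C5–C10 is also the ring-fusion bond, one intramolecular Diels–Alder reaction of an acyclic triene closes rings A and B together and sets C4, C5 and C10. Olefin geometry fixes C4/C5 and the trans fusion; the C9 stereocentre selects the diene face. The precursor is a 1,7,9-decatriene whose tether already holds the C7=C8 enoate and the ketal-protected side chain. C9 and the (E)-diene come from a Johnson–Claisen chirality transfer.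

Key step: step 11

Remark on numbering: abietane numbers are used throughout (ring A = C1–C5, C10; ring B = C5–C10; C18 = carboxyl carbon on C4; C14 = carboxyl carbon on C8; C11–C13 = keto side chain on C9); α is the face of H-5, β the face of the C10 methyl.
Assumption: the ProPhenol antipode written in step 3 is taken to be the one that delivers the (R)-carbinol; should the sense be the reverse, the other antipode is used.

Step 1
Reactants: 1 (3-methylbutan-2-one); 2 (1-bromo-3-methylbut-2-ene, prenyl bromide)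
Product: 3 ketone 2,7-dimethyloct-6-en-3-one
Conditions: LiN(iPr)2, THF, −78 °C; then 2, −78 → 0 °C
Reagents that add atoms: none
Why: Kinetic enolate alkylation: LiN(iPr)2 deprotonates the methyl ketone at CH3 at −78 °C and the lithium enolate displaces the allylic bromide (SN2), which assembles C9–C13 with the isopropyl ketone and creates no stereocentre.

Step 2
Reactants: 3 (2,7-dimethyloct-6-en-3-one)
Product: 5 enal (2E)-2,7-dimethyl-6-oxooct-2-enal, via allylic alcohol 4 (not isolated)
Conditions: SeO2 (0.5 equiv), t-BuOOH, CH2Cl2, 23 °C; then MnO2, CH2Cl2, 23 °C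
Reagents that add atoms: selenium dioxide, O=[Se]=O; tert-butyl hydroperoxide, CC(C)(C)OO (the new oxygen is delivered by SeO2, which the hydroperoxide regenerates)
Why: Allylic oxidation by SeO2 (ene reaction then [2,3]-sigmatropic shift) attacks only the methyl group trans to the chain on the trisubstituted olefin, and MnO2 then oxidises only the allylic alcohol, so the (E)-enal should result with the saturated ketone untouched.

Step 3
Reactants: 5 ((2E)-2,7-dimethyl-6-oxooct-2-enal); 6 (ethynyltrimethylsilane)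
Product: 7 enynol (6E,8R)-8-hydroxy-2,7-dimethyl-10-(trimethylsilyl)dec-6-en-9-yn-3-one
Conditions: ZnMe2, (S,S)-ProPhenol (10 mol %), toluene, 0 °C; aq. NH4Cl
Reagents that add atoms: none
Why: Catalytic asymmetric alkynylation (1,2-addition of the alkynylzinc formed from 6 and ZnMe2 inside the chiral dinuclear zinc–ProPhenol complex): the aldehyde reacts while the hindered ketone does not, and the ligand controls the enal face so that the new carbinol centre (the future C1) is R.

Step 4
Reactants: 7 (enynol); 8 (1,1,1-trimethoxyethane, trimethyl orthoacetate)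
Product: 9 ester methyl (3S,4E)-4-methyl-3-(4-methyl-3-oxopentyl)-7-(trimethylsilyl)hept-4-en-6-ynoate
Conditions: 8 (excess), EtCO2H (cat.), xylene, 135 °C (MeOH distilled off); then 1 M HCl, THF, 23 °C (brief)
Reagents that add atoms: none
Why: Johnson–Claisen (orthoester) rearrangement: the mixed ketene acetal shifts [3,3] through the trisubstituted olefin in a chair transition state with the alkynyl group equatorial, which should give the (E)-C10=C1 bond and transfer the carbinol chirality suprafacially to C9 (R-carbinol plus E-olefin gives the required C9 configuration), the shift through the silyl-capped alkyne being higher in energy; the acidic work-up returns any ketone dimethyl ketal to the ketone.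

Step 5
Reactants: 9 (keto ester)
Product: 10 ketal methyl (3S,4E)-4-methyl-3-{2-[2-(propan-2-yl)-1,3-dioxolan-2-yl]ethyl}-7-(trimethylsilyl)hept-4-en-6-ynoate
Conditions: TMSOCH2CH2OTMS, TMSOTf (cat.), CH2Cl2, −78 → −20 °C; pyridine quench
Reagents that add atoms: 1,2-bis(trimethylsilyloxy)ethane, C[Si](C)(C)OCCO[Si](C)(C)C
Why: Ketalisation under TMSOTf catalysis with the bis-silyl ether of ethylene glycol (driven by formation of hexamethyldisiloxane) masks the enolisable ketone before ester enolate chemistry and leaves the ester, the enyne and C9 untouched.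

Step 6
Reactants: 10 (ketal ester); 11 (3-[(tert-butyldimethylsilyl)oxy]propanal)
Product: 12 aldol adduct methyl 5-[(tert-butyldimethylsilyl)oxy]-3-hydroxy-2-[(3S,4E)-4-methyl-1-[2-(propan-2-yl)-1,3-dioxolan-2-yl]-7-(trimethylsilyl)hept-4-en-6-yn-3-yl]pentanoate (mixture at C7 and C8)
Conditions: LiN(iPr)2, THF, −78 °C; then 11, −78 °C; aq. NH4Cl
Reagents that add atoms: none
Why: Aldol addition of the lithium ester enolate (C8) to aldehyde 11 forms the C7–C8 bond; the two new centres (C7, C8) form unselectively and both are destroyed in step 7.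

Step 7
Reactants: 12 (aldol adduct)
Product: 14 enoate methyl (2E)-5-[(tert-butyldimethylsilyl)oxy]-2-[(3R,4E)-4-methyl-1-[2-(propan-2-yl)-1,3-dioxolan-2-yl]-7-(trimethylsilyl)hept-4-en-6-yn-3-yl]pent-2-enoate, via mesylate 13 (not isolated)
Conditions: MsCl, Et3N, CH2Cl2, 0 °C; then DBU, 23 °C
Reagents that add atoms: none
Why: Mesylation and E1cB elimination is stereoconvergent: both aldol diastereomers pass through the same ester enolate and expel mesylate to give the conjugated enoate with CO2Me trans to the C6 chain (C6 cis to C9), the tiglate-like geometry that later lets ring B close.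

Step 8
Reactants: 14 (silylated enoate)
Product: 15 alcohol methyl (2E)-5-hydroxy-2-[(3R,4E)-4-methyl-1-[2-(propan-2-yl)-1,3-dioxolan-2-yl]hept-4-en-6-yn-3-yl]pent-2-enoate
Conditions: Bu4NF, THF, 0 → 23 °C
Reagents that add atoms: none
Why: Fluoride-mediated desilylation cleaves the primary silyl ether and the C(sp)–SiMe3 bond in one operation, the ketal and both olefins being inert.

Step 9
Reactants: 15 (terminal enyne)
Product: 16 diene alcohol methyl (2E)-5-hydroxy-2-[(3R,4E)-4-methyl-1-[2-(propan-2-yl)-1,3-dioxolan-2-yl]hepta-4,6-dien-3-yl]pent-2-enoate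
Conditions: H2 (1 atm), Pd/CaCO3 poisoned with Pb(OAc)2, quinoline, EtOAc, 23 °C
Reagents that add atoms: none
Why: Lindlar semihydrogenation adds one equivalent of H2 syn to the terminal alkyne and should stop at the vinyl group, which completes the diene C10(CH3)=C1–C2=C3 with C9 trans to C2 without touching the trisubstituted olefins.

Step 10
Reactants: 16 (diene alcohol); 17 (methyl 2-(triphenyl-λ5-phosphanylidene)propanoate)
Product: 19 triene dimethyl (2E,5E)-2-methyl-6-[(3R,4E)-4-methyl-1-[2-(propan-2-yl)-1,3-dioxolan-2-yl]hepta-4,6-dien-3-yl]hepta-2,5-dienedioate, via aldehyde 18 (not isolated)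
Conditions: Dess–Martin periodinane, NaHCO3, CH2Cl2, 0 °C; then 17, CH2Cl2, 23 °C
Reagents that add atoms: none
Why: Dess–Martin oxidation gives the sensitive β,γ-unsaturated aldehyde, which is trapped at once in a Wittig reaction with the non-basic stabilised ylide 17 (a reagent type that gives (E)-2-methyl-2-enoates), so the C4=C5 dienophile should carry CO2Me trans to C6.

Step 11
Reactants: 19 (triene)
Product: 20 cycloadduct dimethyl (4R,5R,9R,10S)-13,13-(ethane-1,2-diyldioxy)-13,14-secoabieta-1,7-diene-14,18-dioate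
Conditions: toluene (0.01 M), BHT (cat.), base-washed sealed tube, 180 °C
Reagents that add atoms: none
Why: Thermal, concerted but asynchronous [4+2] cycloaddition (intramolecular Diels–Alder reaction of a terminally ester-activated 1,7,9-decatriene) forms C3–C4 and C5–C10 suprafacially on both components. Ring A closes as the new cyclohexene (C1=C2), and ring B closes at the same time through the four-atom tether C6–C7=C8–C9, whose cis C7=C8 bond pre-organises a half-chair. C4 and C5 follow stereospecifically from the (E)-dienophile (CO2Me trans to C6, hence 4α-CO2Me and 4β-CH3 relative to 5α-H), and the trans fusion (10β-CH3, 5α-H) follows from the (E)-diene with C9 outside reacting through the ester-endo, tether-exo transition state. The diene face is chosen by the C9 stereocentre: in the favoured transition state H-9 eclipses C10=C1 (minimal allylic strain) and the side chain is pseudo-equatorial and anti to the incoming C5, which gives the 9α-H/10β-CH3 relationship. The step needs endo over exo selectivity and this facial selectivity, secured by the olefin geometries and C9. The 1,5-hydrogen shift of the inside methyl should be slower than cyclisation at 180 °C, and any (Z)-C7=C8 isomer cannot cyclise.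

Step 12
Reactants: 20 (cycloadduct)
Product: 21 diester dimethyl (4R,5R,9R,10S)-13,13-(ethane-1,2-diyldioxy)-13,14-secoabiet-7-ene-14,18-dioate
Conditions: H2 (1 atm), RhCl(PPh3)3 (5 mol %), benzene/EtOH, 23 °C
Reagents that add atoms: none
Why: Homogeneous hydrogenation with RhCl(PPh3)3 should reduce the cis-disubstituted C1=C2 bond and leave the trisubstituted, ester-conjugated C7=C8 bond; no stereocentre is formed or touched.

Step 13
Reactants: 21 (diester ketal)
Product: 23 target (4R,5R,9R,10S)-13-oxo-13,14-secoabiet-7-ene-14,18-dioic acid, via ketal diacid 22 (not isolated)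
Conditions: KOH, HOCH2CH2OH/H2O, 120 °C; then 2 M HCl, THF, 23 °C
Reagents that add atoms: potassium hydroxide, [K+].[OH-]; water, O
Why: Saponification of the conjugated C14 ester and, under forcing conditions, of the hindered equatorial C18 ester is run while the ketone is still masked (no aldol chemistry), and the acidic work-up hydrolyses the dioxolane; none of C4, C5, C9 and C10 is epimerisable under these conditions.

**Compound list**

1 | 3-methylbutan-2-one | CC(=O)C(C)C | starting material
2 | 1-bromo-3-methylbut-2-ene (prenyl bromide) | CC(C)=CCBr | starting material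
3 | 2,7-dimethyloct-6-en-3-one | CC(C)C(=O)CCC=C(C)C | intermediate
4 | (6E)-8-hydroxy-2,7-dimethyloct-6-en-3-one | CC(C)C(=O)CC/C=C(\C)CO | intermediate
5 | (2E)-2,7-dimethyl-6-oxooct-2-enal | CC(C)C(=O)CC/C=C(\C)C=O | intermediate
6 | ethynyltrimethylsilane | C#C[Si](C)(C)C | starting material
7 | (6E,8R)-8-hydroxy-2,7-dimethyl-10-(trimethylsilyl)dec-6-en-9-yn-3-one | CC(C)C(=O)CC/C=C(\C)[C@@H](O)C#C[Si](C)(C)C | intermediate
8 | 1,1,1-trimethoxyethane (trimethyl orthoacetate) | CC(OC)(OC)OC | starting material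
9 | methyl (3S,4E)-4-methyl-3-(4-methyl-3-oxopentyl)-7-(trimethylsilyl)hept-4-en-6-ynoate | CC(C)C(=O)CC[C@@H](CC(=O)OC)/C(C)=C/C#C[Si](C)(C)C | intermediate
10 | methyl (3S,4E)-4-methyl-3-{2-[2-(propan-2-yl)-1,3-dioxolan-2-yl]ethyl}-7-(trimethylsilyl)hept-4-en-6-ynoate | CC(C)C1(CC[C@@H](CC(=O)OC)/C(C)=C/C#C[Si](C)(C)C)OCCO1 | intermediate
11 | 3-[(tert-butyldimethylsilyl)oxy]propanal | O=CCCO[Si](C)(C)C(C)(C)C | starting material
12 | methyl 5-[(tert-butyldimethylsilyl)oxy]-3-hydroxy-2-[(3S,4E)-4-methyl-1-[2-(propan-2-yl)-1,3-dioxolan-2-yl]-7-(trimethylsilyl)hept-4-en-6-yn-3-yl]pentanoate (mixture at C7, C8) | CC(C)C1(CC[C@@H](C(C(=O)OC)C(O)CCO[Si](C)(C)C(C)(C)C)/C(C)=C/C#C[Si](C)(C)C)OCCO1 | intermediate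
13 | methanesulfonate of 12 (3-(methanesulfonyloxy) ester) | CC(C)C1(CC[C@@H](C(C(=O)OC)C(OS(C)(=O)=O)CCO[Si](C)(C)C(C)(C)C)/C(C)=C/C#C[Si](C)(C)C)OCCO1 | intermediate
14 | methyl (2E)-5-[(tert-butyldimethylsilyl)oxy]-2-[(3R,4E)-4-methyl-1-[2-(propan-2-yl)-1,3-dioxolan-2-yl]-7-(trimethylsilyl)hept-4-en-6-yn-3-yl]pent-2-enoate | CC(C)C1(CC[C@@H](/C(C(=O)OC)=C\CCO[Si](C)(C)C(C)(C)C)/C(C)=C/C#C[Si](C)(C)C)OCCO1 | intermediate
15 | methyl (2E)-5-hydroxy-2-[(3R,4E)-4-methyl-1-[2-(propan-2-yl)-1,3-dioxolan-2-yl]hept-4-en-6-yn-3-yl]pent-2-enoate | CC(C)C1(CC[C@@H](/C(C(=O)OC)=C\CCO)/C(C)=C/C#C)OCCO1 | intermediate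
16 | methyl (2E)-5-hydroxy-2-[(3R,4E)-4-methyl-1-[2-(propan-2-yl)-1,3-dioxolan-2-yl]hepta-4,6-dien-3-yl]pent-2-enoate | CC(C)C1(CC[C@@H](/C(C(=O)OC)=C\CCO)/C(C)=C/C=C)OCCO1 | intermediate
17 | methyl 2-(triphenyl-λ5-phosphanylidene)propanoate | COC(=O)C(C)=P(c1ccccc1)(c1ccccc1)c1ccccc1 | starting material
18 | methyl (2E)-5-oxo-2-[(3R,4E)-4-methyl-1-[2-(propan-2-yl)-1,3-dioxolan-2-yl]hepta-4,6-dien-3-yl]pent-2-enoate | CC(C)C1(CC[C@@H](/C(C(=O)OC)=C\CC=O)/C(C)=C/C=C)OCCO1 | intermediate
19 | dimethyl (2E,5E)-2-methyl-6-[(3R,4E)-4-methyl-1-[2-(propan-2-yl)-1,3-dioxolan-2-yl]hepta-4,6-dien-3-yl]hepta-2,5-dienedioate | CC(C)C1(CC[C@@H](/C(C(=O)OC)=C\C/C=C(\C)C(=O)OC)/C(C)=C/C=C)OCCO1 | intermediate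
20 | dimethyl (4R,5R,9R,10S)-13,13-(ethane-1,2-diyldioxy)-13,14-secoabieta-1,7-diene-14,18-dioate (trans-decalin; 10β-CH3, 4β-CH3, 4α-CO2Me, 5α-H, 9α-H) | CC(C)C1(CC[C@H]2C(C(=O)OC)=CC[C@@H]3[C@]2(C)C=CC[C@@]3(C)C(=O)OC)OCCO1 | intermediate
21 | dimethyl (4R,5R,9R,10S)-13,13-(ethane-1,2-diyldioxy)-13,14-secoabiet-7-ene-14,18-dioate | CC(C)C1(CC[C@H]2C(C(=O)OC)=CC[C@@H]3[C@]2(C)CCC[C@@]3(C)C(=O)OC)OCCO1 | intermediate
22 | (4R,5R,9R,10S)-13,13-(ethane-1,2-diyldioxy)-13,14-secoabiet-7-ene-14,18-dioic acid | CC(C)C1(CC[C@H]2C(C(=O)O)=CC[C@@H]3[C@]2(C)CCC[C@@]3(C)C(=O)O)OCCO1 | intermediate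
23 | (4R,5R,9R,10S)-13-oxo-13,14-secoabiet-7-ene-14,18-dioic acid | CC(C)C(=O)CC[C@H]1C(C(=O)O)=CC[C@@H]2[C@]1(C)CCC[C@@]2(C)C(=O)O | target

**Step count and risks**

Total steps: 13. Longest linear sequence: 13 steps (1 → 23); 2, 6, 8, 11 and 17 are commercial.

Steps most likely to fail:

1. Step 11. Bond formation at the fully substituted diene terminus C10 may be slow enough for thermal diene isomerisation (1,5-hydrogen shift of the inside methyl) and oligomerisation to compete, and endo/exo or facial discrimination may be insufficient. The fallback sets out from 16 and comes back at 20. Oxidation as in step 10 gives aldehyde 18, and a Wittig reaction with 2-(triphenylphosphoranylidene)propanal gives the (E)-2-methyl trienal F1. Me2AlCl in CH2Cl2 at −78 to −30 °C promotes the intramolecular Diels–Alder reaction of this enal (Lewis-acid activation, stronger endo preference, no thermal hydrogen shift) to the cycloadduct aldehyde F2. Oxidation with NaClO2/NaH2PO4/2-methylbut-2-ene gives the carboxylic acid F3, and Me3SiCHN2 in MeOH/toluene returns diester 20.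

2. Step 4. A competing sigmatropic shift through the alkynyl arm, acid-promoted ionisation of the doubly activated carbinol at 135 °C, or erosion of E-selectivity and chirality transfer may occur. The fallback sets out from 7 and comes back at 9. Acetylation (Ac2O, pyridine, DMAP) gives the acetate F4. An Ireland–Claisen rearrangement (LiN(iPr)2 added to F4 and Me3SiCl in THF at −78 °C, then 23 °C; the ketone is held as its silyl enol ether until the aqueous acid work-up) should run at ambient temperature through the same chair and give the acid F5. Me3SiCHN2 converts it into 9.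

3. Step 7. Geometric control in the elimination may be lost, giving the (Z)-enoate, in which C6 and C9 are trans and ring B cannot close. The fallback sets out from 12 and comes back at 14. Dess–Martin oxidation gives the β-keto ester F6. Its chelated sodium enolate (NaH, then Tf2O, CH2Cl2, −78 °C) is triflated to the (Z)-enol triflate F7 (OTf cis to CO2Me). Reduction with HCO2H/Bu3N under Pd(OAc)2/PPh3 catalysis (DMF, 60 °C) replaces OTf by H with retention of olefin geometry and gives 14 as a single olefin isomer.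

**Further compounds**

F1 | step 11 | methyl (2E,5E)-6-methyl-2-[(3R,4E)-4-methyl-1-[2-(propan-2-yl)-1,3-dioxolan-2-yl]hepta-4,6-dien-3-yl]-7-oxohepta-2,5-dienoate | CC(C)C1(CC[C@@H](/C(C(=O)OC)=C\C/C=C(\C)C=O)/C(C)=C/C=C)OCCO1
F2 | step 11 | methyl (4R,5R,9R,10S)-13,13-(ethane-1,2-diyldioxy)-18-oxo-13,14-secoabieta-1,7-dien-14-oate | CC(C)C1(CC[C@H]2C(C(=O)OC)=CC[C@@H]3[C@]2(C)C=CC[C@@]3(C)C=O)OCCO1
F3 | step 11 | (4R,5R,9R,10S)-13,13-(ethane-1,2-diyldioxy)-14-methoxy-14-oxo-13,14-secoabieta-1,7-dien-18-oic acid | CC(C)C1(CC[C@H]2C(C(=O)OC)=CC[C@@H]3[C@]2(C)C=CC[C@@]3(C)C(=O)O)OCCO1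
F4 | step 4 | (3R,4E)-4,9-dimethyl-8-oxo-1-(trimethylsilyl)dec-4-en-1-yn-3-yl acetate | CC(C)C(=O)CC/C=C(\C)[C@@H](OC(C)=O)C#C[Si](C)(C)C
F5 | step 4 | (3S,4E)-4-methyl-3-(4-methyl-3-oxopentyl)-7-(trimethylsilyl)hept-4-en-6-ynoic acid | CC(C)C(=O)CC[C@@H](CC(=O)O)/C(C)=C/C#C[Si](C)(C)C
F6 | step 7 | methyl 5-[(tert-butyldimethylsilyl)oxy]-3-oxo-2-[(3S,4E)-4-methyl-1-[2-(propan-2-yl)-1,3-dioxolan-2-yl]-7-(trimethylsilyl)hept-4-en-6-yn-3-yl]pentanoate (C8 epimers) | CC(C)C1(CC[C@@H](C(C(=O)OC)C(=O)CCO[Si](C)(C)C(C)(C)C)/C(C)=C/C#C[Si](C)(C)C)OCCO1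
F7 | step 7 | methyl (2Z)-5-[(tert-butyldimethylsilyl)oxy]-2-[(3R,4E)-4-methyl-1-[2-(propan-2-yl)-1,3-dioxolan-2-yl]-7-(trimethylsilyl)hept-4-en-6-yn-3-yl]-3-[(trifluoromethanesulfonyl)oxy]pent-2-enoate | CC(C)C1(CC[C@@H](/C(C(=O)OC)=C(/OS(=O)(=O)C(F)(F)F)CCO[Si](C)(C)C(C)(C)C)/C(C)=C/C#C[Si](C)(C)C)OCCO1
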